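**Assumptions (one line each):** Commercial hesperetin is the natural (2S) enantiomer; E‑geranyl bromide is commercial. A (2S)‑flavanone and a (2R,3R)‑dihydroflavonol have the same spatial arrangement at C2, because the CIP label flips when OH is added at C3.

## Retrosynthetic overview
1. Target ⇒ 3‑hydroxylation of a 6‑geranylflavanone. Trans attack relative to the 2‑aryl group sets C3 from C2.
2. 6‑Geranylflavanone ⇒ ortho C–H geranylation of (2S)‑hesperetin. This is the key C–C bond, formed photochemically.
3. All three rings (A, B, C) are already present in hesperetin, so no ring is built. The only stereocentre that is bought is C2; C3 is set by C2.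

## Route

**Step 1**
Reactants: 1 (2S)‑hesperetin; 2 (E)‑geranyl bromide
Product: 3 (2S)‑6‑geranylhesperetin
Conditions: 2 (1.5 equiv), Cs2CO3 (1.0 equiv), MeCN (0.05 M), Ar, 390 nm LEDs, 10 °C, 16 h
Reagents that add atoms: none
Why: Proposed new method: Visible light excites a charge‑transfer complex between the 7‑phenolate of 1 and geranyl bromide. Single‑electron transfer and C–Br cleavage give a caged phenoxyl/geranyl radical pair. The pair recombines at the less hindered primary allyl terminus, so the E geometry is kept. Recombination occurs at C6, which lies ortho to both the 5‑ and 7‑oxygens, and tautomerisation restores the phenol. The closest known chemistry is EDA‑complex photoalkylation of phenolates with α‑bromocarbonyls and perfluoroalkyl iodides, together with radical‑pair recombination in the photo‑Claisen rearrangement. The reaction is run with one equivalent of weak base and no heat, and the 7‑phenolate suppresses enolisation at C3, so ring‑opening racemisation at C2 is minimised. C2 is untouched.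

**Step 2**
Reactants: 3; 4 trimethylsilyl triflate
Product: 5 tri‑O‑TMS ether of the 4‑silyloxy‑2H‑chromene (silyl enol ether), with C2 (S‑flavanone geometry) retained
Conditions: 4 (4.5 equiv), Et3N (6 equiv), CH2Cl2, 0 °C → rt, 2 h; evaporate, triturate with dry hexane, and use directly
Reagents that add atoms: TMSOTf, C[Si](C)(C)OS(=O)(=O)C(F)(F)F
Why: Et3N‑buffered TMSOTf silylates the three phenols and converts the ketone to its silyl enol ether (Mukaiyama‑type enol silylation). This protects the phenols and activates C3 without strong base, so C2 is not epimerised.

**Step 3**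
Reactants: 5; 6 dimethyldioxirane
Product: 7 4'‑O‑methyldiplacol, (2R,3R)
Conditions: 6 (1.1 equiv, ~0.08 M in acetone), CH2Cl2, −78 → 0 °C, 1 h; then AcOH/MeOH/H2O (5:4:1), rt, 30 min (one pot)
Reagents that add atoms: DMDO, CC1(C)OO1 (its O ends up as the 3‑OH)
Why: This is a Rubottom oxidation. DMDO epoxidises the electron‑rich enol ether much faster than the isolated trisubstituted olefins at −78 °C. It attacks the face anti to the pseudo‑axial 2‑aryl group, so the new C3–O bond is trans to the aryl. Epoxide opening and 1,4‑silyl shift give the 3‑OTMS ketone, and mild acid removes all TMS groups. The product is the 2,3‑trans (2R,3R) dihydroflavonol, which is also the thermodynamically preferred isomer.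

## Compound list
1 | (2S)‑hesperetin | COc1ccc([C@H]2Oc3cc(O)cc(O)c3C(=O)C2)cc1O | starting material
2 | (E)‑geranyl bromide | BrC/C=C(\C)CCC=C(C)C | starting material
3 | (2S)‑6‑geranylhesperetin | COc1ccc([C@H]2Oc3cc(O)c(C/C=C(\C)CCC=C(C)C)c(O)c3C(=O)C2)cc1O | intermediate
4 | trimethylsilyl triflate | C[Si](C)(C)OS(=O)(=O)C(F)(F)F | reagent
5 | tetra‑O‑TMS silyl enol ether of 3 | COc1ccc([C@H]2Oc3cc(O[Si](C)(C)C)c(C/C=C(\C)CCC=C(C)C)c(O[Si](C)(C)C)c3C(O[Si](C)(C)C)=C2)cc1O[Si](C)(C)C | intermediate
6 | dimethyldioxirane | CC1(C)OO1 | reagent
7 | 4'‑O‑methyldiplacol | COc1ccc([C@H]2Oc3cc(O)c(C/C=C(\C)CCC=C(C)C)c(O)c3C(=O)[C@@H]2O)cc1O | target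

**Total steps:** 3. **Longest linear sequence:** 3.

## Three steps most likely to fail
1. **Step 1 (proposed new photochemical geranylation).** The risks are a C6/C8 mixture, dark SN2 O‑geranylation at 7‑O, and partial racemisation at C2.
   Fallback: acid‑mediated electrophilic C‑geranylation of 1 with geraniol and BF3·OEt2 in dioxane, then separation of the C6 and C8 isomers by preparative HPLC. This is known chemistry.
2. **Step 3 (Rubottom step).** DMDO may also epoxidise a geranyl olefin, and the trans selectivity may be eroded.
   Fallback: reverse the order. Hydroxylate 1 first by Steps 2–3 (no olefin present) to give 4'‑O‑methyltaxifolin, then install the geranyl group by the Step 1 fallback.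
3. **Step 2 (persilylation and enol silylation).** TMSOTf could cyclise the geranyl chain, or silylation of the H‑bonded ketone could be incomplete.
   Fallback: protect the three phenols of 3 as MOM ethers, form the lithium enolate with LiHMDS at −78 °C, and hydroxylate with achiral 2‑(phenylsulfonyl)‑3‑phenyloxaziridine (trans to the 2‑aryl). Then remove the MOM groups with MgBr2·OEt2/Me2S.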